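Numbering: C1 is the lactone carbonyl, C2=C3 the tetrasubstituted alkene (C3 carries CH2OAc), C4–C8 the chain with the C6=C7 alkene, C9 the O-bearing carbon and C10 the methine with the side chain. The C2–C10 bond belongs to both the five-membered lactone and the nine-membered carbocycle; cutting it merges them into a ten-membered β-keto macrolactone (C3 as ketone) with a chlorine on exocyclic C10. The key step stitches this ring: the C2 enolate, flanked by C1 and C3, displaces chloride at C10 with inversion, closing lactone and carbocycle at once and setting the trans C9/C10 relationship. The C3 ketone is later turned into the alkene through its enol triflate.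

Key step: step 10

Assumption: (2R,5R)-2,5-diphenylpyrrolidine is taken to deliver the 2S chloride (chlorine enters anti to the phenyl group next to the enamine); if the sense proves opposite, its enantiomer is used.

Step 1
Reactants: 1 (S)-citronellal
Product: 2 (2S,3S)-2-chloro-3,7-dimethyloct-6-enal
Conditions: N-chlorosuccinimide, (2R,5R)-2,5-diphenylpyrrolidine (10 mol %), CH2Cl2, 0 °C to rt; crude product used at once
Reagents that add atoms: N-chlorosuccinimide O=C1CCC(=O)N1Cl
Why: Organocatalytic enamine α-chlorination, in which the C2-symmetric amine shields one enamine face so that the C10 centre is set by the catalyst and not by the neighbouring methyl centre.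

Step 2
Reactants: 3 methyl 3-methylbut-2-enoate
Product: 5 1-methoxy-3-methyl-1-(trimethylsilyloxy)buta-1,3-diene, via lithium dienolate 4 (not isolated)
Conditions: LiN(i-Pr)2, THF, −78 °C; Me3SiCl, −78 °C to rt; distillation
Reagents that add atoms: chlorotrimethylsilane C[Si](C)(C)Cl
Why: γ-Deprotonation of the senecioate and O-silylation of the dienolate (silyl dienol ether formation); no stereocentre is formed.

Step 3
Reactants: 2 (2S,3S)-2-chloro-3,7-dimethyloct-6-enal; 5 1-methoxy-3-methyl-1-(trimethylsilyloxy)buta-1,3-diene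
Product: 7 methyl (2E,5R,6S,7S)-6-chloro-5-hydroxy-3,7,11-trimethyldodeca-2,10-dienoate, via trimethylsilyl ether 6 (not isolated)
Conditions: 2 and 5 premixed, BF3·OEt2 added last, CH2Cl2, −78 °C; aqueous HCl, THF work-up
Reagents that add atoms: none
Why: Vinylogous Mukaiyama aldol reaction at the γ-carbon, in which Cornforth (polar Felkin–Anh) attack anti to chlorine sets C9 (5R, 5,6-anti) and the extended dienolate gives the 2E enoate that becomes the E C6=C7 alkene.

Step 4
Reactants: 7 methyl (2E,5R,6S,7S)-6-chloro-5-hydroxy-3,7,11-trimethyldodeca-2,10-dienoate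
Product: 8 methyl (2E,5R,6S,7S)-5-(tert-butyldimethylsilyloxy)-6-chloro-3,7,11-trimethyldodeca-2,10-dienoate
Conditions: TBSOTf, 2,6-lutidine, CH2Cl2, −78 to 0 °C
Reagents that add atoms: tert-butyldimethylsilyl trifluoromethanesulfonate CC(C)(C)[Si](C)(C)OS(=O)(=O)C(F)(F)F
Why: Silylation of the secondary alcohol masks it during the hydride reduction, bromination and dienolate alkylation that follow; no stereocentre is touched.

Step 5
Reactants: 8 methyl (2E,5R,6S,7S)-5-(tert-butyldimethylsilyloxy)-6-chloro-3,7,11-trimethyldodeca-2,10-dienoate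
Product: 9 (2E,5R,6S,7S)-5-(tert-butyldimethylsilyloxy)-6-chloro-3,7,11-trimethyldodeca-2,10-dien-1-ol
Conditions: i-Bu2AlH (2.5 equiv), CH2Cl2, −78 °C; Rochelle salt work-up
Reagents that add atoms: none
Why: 1,2-Reduction of the conjugated ester by i-Bu2AlH gives the E allylic alcohol, and the chloride and silyl ether are inert at −78 °C.

Step 6
Reactants: 9 (2E,5R,6S,7S)-5-(tert-butyldimethylsilyloxy)-6-chloro-3,7,11-trimethyldodeca-2,10-dien-1-ol
Product: 10 (2E,5R,6S,7S)-1-bromo-5-(tert-butyldimethylsilyloxy)-6-chloro-3,7,11-trimethyldodeca-2,10-diene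
Conditions: CBr4, PPh3, CH2Cl2, −20 °C
Reagents that add atoms: tetrabromomethane BrC(Br)(Br)Br
Why: Appel bromination of the primary allylic alcohol proceeds by SN2 displacement without allylic shift or change of alkene geometry.

Step 7
Reactants: 10 (2E,5R,6S,7S)-1-bromo-5-(tert-butyldimethylsilyloxy)-6-chloro-3,7,11-trimethyldodeca-2,10-diene; 11 2,2,6-trimethyl-4H-1,3-dioxin-4-one
Product: 13 6-[(3E,6R,7S,8S)-6-(tert-butyldimethylsilyloxy)-7-chloro-4,8,12-trimethyltrideca-3,11-dien-1-yl]-2,2-dimethyl-4H-1,3-dioxin-4-one, via lithium dienolate 12 (not isolated)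
Conditions: 11, LiN(i-Pr)2, THF/DMPU, −78 °C; then 10, −78 to −40 °C
Reagents that add atoms: none
Why: Vinylogous (γ) alkylation of the dioxinone dienolate by the allylic bromide forms the C4–C5 bond, and the hindered secondary chloride does not react at this temperature.

Step 8
Reactants: 13 6-[(3E,6R,7S,8S)-6-(tert-butyldimethylsilyloxy)-7-chloro-4,8,12-trimethyltrideca-3,11-dien-1-yl]-2,2-dimethyl-4H-1,3-dioxin-4-one
Product: 14 6-[(3E,6R,7S,8S)-7-chloro-6-hydroxy-4,8,12-trimethyltrideca-3,11-dien-1-yl]-2,2-dimethyl-4H-1,3-dioxin-4-one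
Conditions: HF·pyridine, THF/pyridine, 0 °C to rt
Reagents that add atoms: none
Why: Desilylation by HF under acidic conditions avoids the free alkoxide that would close the chlorohydrin to an epoxide, and the dioxinone is stable to this reagent.

Step 9
Reactants: 14 6-[(3E,6R,7S,8S)-7-chloro-6-hydroxy-4,8,12-trimethyltrideca-3,11-dien-1-yl]-2,2-dimethyl-4H-1,3-dioxin-4-one
Product: 16 (7E,10R)-10-[(1S,2S)-1-chloro-2,6-dimethylhept-5-en-1-yl]-8-methyloxacyclodec-7-ene-2,4-dione, via acylketene 15 (not isolated)
Conditions: toluene, 110 °C, slow addition to a final 0.5 mM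
Reagents that add atoms: none
Why: Retro-[4+2] loss of acetone gives an acylketene that is trapped by the C9 hydroxyl at high dilution (Boeckman-type acylketene macrolactonisation), which gives the ten-membered β-keto lactone under neutral conditions without touching a stereocentre.

Step 10
Reactants: 16 (7E,10R)-10-[(1S,2S)-1-chloro-2,6-dimethylhept-5-en-1-yl]-8-methyloxacyclodec-7-ene-2,4-dione
Product: 18 (5E,8R,11S)-6-methyl-11-[(2S)-6-methylhept-5-en-2-yl]-9-oxabicyclo[6.2.1]undec-5-ene-2,10-dione, via caesium enolate 17 (not isolated)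
Conditions: Cs2CO3 (1.5 equiv), dry MeCN, 70 °C; aqueous NH4Cl work-up
Reagents that add atoms: none
Why: Cs2CO3 deprotonates C2 between the C1 and C3 carbonyls and the enolate carbon displaces chloride at C10 from the backside, an intramolecular SN2 C-alkylation of a β-keto ester enolate that stitches the macrolactone across. The closest known reaction types are the C-alkylation of β-keto ester enolates by secondary halides and the Lacey–Dieckmann closure, which builds the same α-acyl γ-lactone ring through the same ester tether. The lactone closes 5-exo-tet with the enolate exocyclic to the new ring through the C3 ketone (enolexo, allowed), and the nine-membered carbocycle closes at the same time as the transannular consequence of that bond, so no separate medium-ring cyclisation is needed. C10 is set by inversion of the S chloride from step 1, which with the fixed C9 centre gives the trans lactone, while C2 is formed as an enolisable centre that is erased in step 11. The step needs C-alkylation to beat O-alkylation and loss of HCl: five-membered C-closure is favoured over seven-membered closure through the ketone oxygen, the stabilised enolate is a weak base, and the anti chlorohydrin places O–C9 and C10–Cl anti-periplanar so that the C–Cl σ* lies under C2.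

Step 11
Reactants: 18 (5E,8R,11S)-6-methyl-11-[(2S)-6-methylhept-5-en-2-yl]-9-oxabicyclo[6.2.1]undec-5-ene-2,10-dione
Product: 20 (1Z,5E,8R,11S)-6-methyl-11-[(2S)-6-methylhept-5-en-2-yl]-10-oxo-9-oxabicyclo[6.2.1]undeca-1,5-dien-2-yl trifluoromethanesulfonate, via sodium enolate 19 (not isolated)
Conditions: NaH, Et2O/THF, 0 °C; Tf2O, −78 to 0 °C
Reagents that add atoms: trifluoromethanesulfonic anhydride O=S(=O)(OS(=O)(=O)C(F)(F)F)C(F)(F)F
Why: O-Triflation of the β-keto lactone enolate, where the chelated enolate that keeps C4 cis to C10 (cis alkene inside the nine-membered ring) is the only unstrained geometry, so the triflate oxygen ends up cis to the lactone carbonyl as the target alkene requires.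

Step 12
Reactants: 20 (1Z,5E,8R,11S)-6-methyl-11-[(2S)-6-methylhept-5-en-2-yl]-10-oxo-9-oxabicyclo[6.2.1]undeca-1,5-dien-2-yl trifluoromethanesulfonate; 21 (tributylstannyl)methanol
Product: 23 [(1Z,5E,8R,11S)-6-methyl-11-[(2S)-6-methylhept-5-en-2-yl]-10-oxo-9-oxabicyclo[6.2.1]undeca-1,5-dien-2-yl]methyl acetate, via hydroxymethyl lactone 22 (not isolated)
Conditions: Pd(PPh3)4 (5 mol %), LiCl, 1,4-dioxane, 80 °C; then Ac2O, pyridine, DMAP, 0 °C to rt
Reagents that add atoms: acetic anhydride CC(=O)OC(C)=O
Why: Stille coupling (Migita–Kosugi hydroxymethylation) replaces the triflate with retention of alkene geometry, and acetylation in the same flask caps the primary alcohol before it can attack the lactone carbonyl.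

Compound list
1 | (S)-citronellal, (3S)-3,7-dimethyloct-6-enal | O=CC[C@@H](C)CCC=C(C)C | starting material
2 | (2S,3S)-2-chloro-3,7-dimethyloct-6-enal | O=C[C@@H](Cl)[C@@H](C)CCC=C(C)C | intermediate
3 | methyl 3-methylbut-2-enoate | COC(=O)C=C(C)C | starting material
4 | lithium dienolate of 3 (lithium 1-methoxy-3-methylbuta-1,3-dien-1-olate) | COC(O[Li])=CC(C)=C | intermediate
5 | 1-methoxy-3-methyl-1-(trimethylsilyloxy)buta-1,3-diene | COC(O[Si](C)(C)C)=CC(C)=C | intermediate
6 | methyl (2E,5R,6S,7S)-6-chloro-3,7,11-trimethyl-5-(trimethylsilyloxy)dodeca-2,10-dienoate | COC(=O)/C=C(\C)C[C@@H](O[Si](C)(C)C)[C@@H](Cl)[C@@H](C)CCC=C(C)C | intermediate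
7 | methyl (2E,5R,6S,7S)-6-chloro-5-hydroxy-3,7,11-trimethyldodeca-2,10-dienoate | COC(=O)/C=C(\C)C[C@@H](O)[C@@H](Cl)[C@@H](C)CCC=C(C)C | intermediate
8 | methyl (2E,5R,6S,7S)-5-(tert-butyldimethylsilyloxy)-6-chloro-3,7,11-trimethyldodeca-2,10-dienoate | COC(=O)/C=C(\C)C[C@@H](O[Si](C)(C)C(C)(C)C)[C@@H](Cl)[C@@H](C)CCC=C(C)C | intermediate
9 | (2E,5R,6S,7S)-5-(tert-butyldimethylsilyloxy)-6-chloro-3,7,11-trimethyldodeca-2,10-dien-1-ol | OC/C=C(\C)C[C@@H](O[Si](C)(C)C(C)(C)C)[C@@H](Cl)[C@@H](C)CCC=C(C)C | intermediate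
10 | (2E,5R,6S,7S)-1-bromo-5-(tert-butyldimethylsilyloxy)-6-chloro-3,7,11-trimethyldodeca-2,10-diene | BrC/C=C(\C)C[C@@H](O[Si](C)(C)C(C)(C)C)[C@@H](Cl)[C@@H](C)CCC=C(C)C | intermediate
11 | 2,2,6-trimethyl-4H-1,3-dioxin-4-one | CC1=CC(=O)OC(C)(C)O1 | starting material
12 | lithium dienolate of 11 (4-lithiooxy-2,2-dimethyl-6-methylidene-6H-1,3-dioxine) | C=C1C=C(O[Li])OC(C)(C)O1 | intermediate
13 | 6-[(3E,6R,7S,8S)-6-(tert-butyldimethylsilyloxy)-7-chloro-4,8,12-trimethyltrideca-3,11-dien-1-yl]-2,2-dimethyl-4H-1,3-dioxin-4-one | CC1(C)OC(=O)C=C(CC/C=C(\C)C[C@@H](O[Si](C)(C)C(C)(C)C)[C@@H](Cl)[C@@H](C)CCC=C(C)C)O1 | intermediate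
14 | 6-[(3E,6R,7S,8S)-7-chloro-6-hydroxy-4,8,12-trimethyltrideca-3,11-dien-1-yl]-2,2-dimethyl-4H-1,3-dioxin-4-one | CC1(C)OC(=O)C=C(CC/C=C(\C)C[C@@H](O)[C@@H](Cl)[C@@H](C)CCC=C(C)C)O1 | intermediate
15 | acylketene, (6E,9R,10S,11S)-10-chloro-9-hydroxy-7,11,15-trimethylhexadeca-1,6,14-triene-1,3-dione | O=C=CC(=O)CC/C=C(\C)C[C@@H](O)[C@@H](Cl)[C@@H](C)CCC=C(C)C | intermediate
16 | (7E,10R)-10-[(1S,2S)-1-chloro-2,6-dimethylhept-5-en-1-yl]-8-methyloxacyclodec-7-ene-2,4-dione | O=C1CC(=O)CC/C=C(\C)C[C@H]([C@@H](Cl)[C@@H](C)CCC=C(C)C)O1 | intermediate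
17 | caesium enolate of 16 (C2=C3 enolate, geometry not fixed) | O=C1C=C([O-])CC/C=C(\C)C[C@H]([C@@H](Cl)[C@@H](C)CCC=C(C)C)O1.[Cs+] | intermediate
18 | (5E,8R,11S)-6-methyl-11-[(2S)-6-methylhept-5-en-2-yl]-9-oxabicyclo[6.2.1]undec-5-ene-2,10-dione (C1 enolisable, configuration not fixed) | O=C1C2C(=O)O[C@H](C/C(C)=C/CC1)[C@H]2[C@@H](C)CCC=C(C)C | intermediate
19 | sodium (1Z,5E,8R,11S)-6-methyl-11-[(2S)-6-methylhept-5-en-2-yl]-10-oxo-9-oxabicyclo[6.2.1]undeca-1,5-dien-2-olate | [Na+].[O-]/C1=C2\C(=O)O[C@H](C/C(C)=C/CC1)[C@H]2[C@@H](C)CCC=C(C)C | intermediate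
20 | (1Z,5E,8R,11S)-6-methyl-11-[(2S)-6-methylhept-5-en-2-yl]-10-oxo-9-oxabicyclo[6.2.1]undeca-1,5-dien-2-yl trifluoromethanesulfonate | O=S(=O)(O/C1=C2\C(=O)O[C@H](C/C(C)=C/CC1)[C@H]2[C@@H](C)CCC=C(C)C)C(F)(F)F | intermediate
21 | (tributylstannyl)methanol | CCCC[Sn](CCCC)(CCCC)CO | starting material
22 | (1Z,5E,8R,11S)-2-(hydroxymethyl)-6-methyl-11-[(2S)-6-methylhept-5-en-2-yl]-9-oxabicyclo[6.2.1]undeca-1,5-dien-10-one | OC/C1=C2\C(=O)O[C@H](C/C(C)=C/CC1)[C@H]2[C@@H](C)CCC=C(C)C | intermediate
23 | [(1Z,5E,8R,11S)-6-methyl-11-[(2S)-6-methylhept-5-en-2-yl]-10-oxo-9-oxabicyclo[6.2.1]undeca-1,5-dien-2-yl]methyl acetate (CNP0356884.2) | CC(=O)OC/C1=C2\C(=O)O[C@H](C/C(C)=C/CC1)[C@H]2[C@@H](C)CCC=C(C)C | target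

Total step count: 12. Longest linear sequence: 11 steps (steps 1 and 3 to 12, from 1); step 2 is a one-step side branch.

Steps most likely to fail

1. Step 10 (key step). The enolate carbon may fail to reach the backside of the hindered secondary C–Cl bond from within the ten-membered ring. O-alkylation through the ester carbonyl oxygen (a five-membered ketene acetal) or loss of HCl towards C11 would then take over. The fallback changes the bond-forming mode from SN2 to carbenoid C–H insertion and sets out from 16. Tin hydride dechlorination (Bu3SnH, AIBN, toluene, 90 °C) should give the dechloro macrolactone F1. Diazo transfer (4-acetamidobenzenesulfonyl azide, Et3N, MeCN) should then give the 3-diazo-2,4-dione F2. With Rh2(O2CC3F7)4 in CH2Cl2 the carbenoid at C2 should insert into a C10–H bond (1,5-insertion of a diazoacetoacetate into its alkoxy chain), the side chain taking the position trans to C8. Insertion at the allylic C8–H is excluded because it would place the E alkene in a seven-membered ring, and the perfluorobutyrate ligand is chosen to disfavour cyclopropanation. The route is rejoined at 18.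

2. Step 9. Medium-ring closure onto the acylketene has to compete with intermolecular capture, so dimeric and oligomeric lactones may form, the more so as the ring must hold an E alkene. The fallback closes the ten-membered ring by C–C instead of C–O bond formation and sets out from 10. HF·pyridine should remove the silyl group to give the bromo chlorohydrin F3. Heating F3 with 11 in toluene at 110 °C (intermolecular acylketene capture) should give the acetoacetate F4. Its dianion (NaH, then n-BuLi, THF, −78 to 0 °C, high dilution) should close the ring by γ-alkylation of the allylic bromide (Weiler dianion alkylation), rejoining the route at 16.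

3. Step 12. Transfer of the hydroxymethyl group to a hindered, tetrasubstituted vinylpalladium species may be slow. At 80 °C the new primary hydroxyl may also attack the lactone carbonyl, so that the acyl group migrates to give the fused butenolide before acetylation. The fallback sets out from 20 and avoids a free alcohol at high temperature. Formylation (Pd(PPh3)4, CO at 1 atm, Bu3SnH, LiCl, THF, 50 °C) should give the aldehyde F5. Luche reduction (NaBH4, CeCl3·7H2O, MeOH, −78 °C) should then give 22, which is acetylated at once (Ac2O, pyridine, DMAP, 0 °C) to reach 23.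

Further compounds
F1 | step 10 | (7E,10S)-10-[(2S)-2,6-dimethylhept-5-en-1-yl]-8-methyloxacyclodec-7-ene-2,4-dione (16 with H in place of Cl) | O=C1CC(=O)CC/C=C(\C)C[C@H](C[C@@H](C)CCC=C(C)C)O1
F2 | step 10 | (7E,10S)-3-diazo-10-[(2S)-2,6-dimethylhept-5-en-1-yl]-8-methyloxacyclodec-7-ene-2,4-dione | O=C1C(=[N+]=[N-])C(=O)CC/C=C(\C)C[C@H](C[C@@H](C)CCC=C(C)C)O1
F3 | step 9 | (2E,5R,6S,7S)-1-bromo-6-chloro-3,7,11-trimethyldodeca-2,10-dien-5-ol | BrC/C=C(\C)C[C@@H](O)[C@@H](Cl)[C@@H](C)CCC=C(C)C
F4 | step 9 | (2E,5R,6S,7S)-1-bromo-6-chloro-3,7,11-trimethyldodeca-2,10-dien-5-yl 3-oxobutanoate | BrC/C=C(\C)C[C@@H](OC(=O)CC(C)=O)[C@@H](Cl)[C@@H](C)CCC=C(C)C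
F5 | step 12 | (1Z,5E,8R,11S)-6-methyl-11-[(2S)-6-methylhept-5-en-2-yl]-10-oxo-9-oxabicyclo[6.2.1]undeca-1,5-diene-2-carbaldehyde | O=C/C1=C2\C(=O)O[C@H](C/C(C)=C/CC1)[C@H]2[C@@H](C)CCC=C(C)C
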